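(The runs were generated by integration from invented constants, and the scatter is random.)

Target plus substrate stood at 100% of the charge at 90.0 min in the ash run, so I booked the flask as one exchange between substrate and target and asked where it ends and how fast it gets there.

- ash: substrate 2 M; gas phase 200 mM (held); catalyst 10 mM; the very flask that is asked about, followed so far
- flask: substrate 2.0 M; gas phase 200 mM (held); catalyst 10 mM; time 8.0 h

- ash (time / min: target / %, substrate / %): 8.00: 1.4, 98.5; 25.0: 4.6, 95.5; 40.0: 5.9, 93.8; 60.0: 8.7, 90.5; 90.0: 12.6, 87.7

(readings scatter by 0.3 percentage points)

- at the start none of the gas phase is in solution

- the target standing at 8.0 h, as a percentage of the substrate charged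
- the change that raises the amount of target at 8.0 h, in percent of the substrate charged most ("none" if none brings more than 2 percentage points) (Saturday's / Sunday's / Thursday's / none)
- amount of target at 8.0 h, in percent of the substrate charged, after Thursday's

- Saturday's: doubling the transfer coefficient of the gas phase, all else as stated
- Sunday's: doubling the saturation concentration of gas phase, all else as stated
- Thursday's: doubling the amount of catalyst, all else as stated

The first rung of my ladder was the dissolving of the gas phase. Over the first 25.0 min the target rose by 0.00184 min⁻¹ of the charge, and over the first 8.00 min by 0.00175 min⁻¹, so I saw no lag and took the gas in solution as steady from the first reading.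

The middle rung was the relaxation. I took the exchange, with the gas held, as pseudo-first-order each way, so that the rate falls in a straight line with the target level and reaches zero at a ceiling, the equilibrium. From 25.0 min to 90.0 min the rate was 0.00123 min⁻¹, lower than before, at a mean level of 8.60% against 2.30%. That line gave a relaxation time τ of 103 min and a ceiling of 21.3%, readings that carry the scatter. The end ratio q, target over substrate once the flask stops moving, was therefore 0.271.

The last rung was the asked time, 4.64 τ, so I committed to 21.1%. Assuming catalyst shortens τ and leaves q alone, Thursday's adds 0.21 percentage points. Saturday's doubles the transfer coefficient of the gas phase, a step in which I saw no lag, so I expected little from it. Assuming each target takes one dissolved gas, Sunday's doubles q and lifts the target to 35.2%, so that was my choice.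

The forecast said 34%, Thursday's and 54%, reading the slowing as “catalyst decay or product inhibition”.

The flask gave 23.7%, with Sunday's best at 15 points gained, Thursday's 0.5 points, Saturday's 0.042 points, and 24.2% after Thursday's.

    dissolved gas ⇌ dormant form (K = 230, k = 0.00120 min⁻¹)
    substrate + dissolved gas + catalyst ⇌ catalyst + target (K = 1.60 M⁻¹, k = 1.00 M⁻² min⁻¹)
    gas phase ⇌ dissolved gas, rate k3*(csat - [dissolved gas]) (kL = 0.690 min⁻¹)

In these equations q is 1.6 M⁻¹ times the 0.200 M of dissolved gas, which is 0.320, and the flask stood at 24.2% after 80.0 h. The neighbour flask, the same charge read at 3.0 h, lies 1.75 τ along, so my q and τ put its target at 17.6%. That neighbour flask gave 18.4% of target and kept 82% of its substrate.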